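If the target is lost through something the catalyst does, a larger charge of catalyst can lower the amount at the end; that was the question before the meeting on elm, oak and cedar.

in all of them: starting material 0.10 M

| charge | coupling partner | protic impurity | catalyst | remark | time |
|---|---|---|---|---|---|
| epsilon | 0.14 M | 0.050 M | 1.2 mM | run made earlier |  |
| delta | 0.048 M | 0.050 M | 1.2 mM | run made earlier |  |
| elm | 0.0950 M | 0.0500 M | 1.2 mM |  | 2.5 d |
| oak | 0.0950 M | 0.0500 M | 2.5 mM |  | 2.5 d |
| cedar | 0.0950 M | 0.0500 M | 5.0 mM |  | 2.5 d |

- epsilon (time / h: target / %, starting material / %): 1.50: 32.0, 63.6; 4.00: 51.9, 39.2; 10.0: 61.6, 24.0; 20.0: 57.6, 19.4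
- delta (time / h: target / %, starting material / %): 1.50: 12.3, 85.4; 4.00: 21.9, 72.4; 10.0: 28.7, 60.3; 20.0: 28.3, 54.6

(each reading ± 0.3 percentage points)

- "hardly changes" means that all values lie within two and a half points (for a concentration: within two and a half percent of the largest)
- no earlier run changes the charge of catalyst; that part of a forecast is a guess

* amount of target at the end, in percent of the starting material charged for elm, oak, cedar, in this order
* the shape of the row from first to last (falls all the way / rises, then falls / hardly changes / falls, then rises / rises all the way)

The process chemist reported that in the epsilon run the target fell from 61.6% at 10.0 h to 57.6% at 20.0 h, and she proposed solving the flask at both ends and joining them. For the late end she took the lifetime of the target, the hours over which a fall is read, divided by the natural logarithm of the ratio of the two readings, which treats the loss as pseudo-first-order. Epsilon gives 6.21 d.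

The analyst objected that the delta run fell less, from 28.7% to 28.3%. The process chemist replied that target may still have been forming in both runs, so this lifetime may be a reading on the long side.

For the early end, the analyst interpolated the 10.0 h readings of both runs by coupling partner, which gave 45.5% for the new charge. The chair noted that no earlier run changes the catalyst, so the meeting guessed that this amount holds for every charge and that the lifetime shrinks in proportion to the charge.

My own reckoning as secretary lets that amount decay from 10.0 h to 2.5 d. It gives 32.5% for elm, 22.6% for oak and 11.2% for cedar, a row that falls all the way.

The forecast differs from this reckoning: it gave 30%, 37% and 41%, shape rises all the way, with the words “so the catalyst dies”.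

The flasks gave 34.1%, 28.2% and 23.0%; the row falls all the way. At the end the isomer of the product stood at 29.1% in elm, 37.3% in oak and 45.1% in cedar.

    starting material + coupling partner ⇌ target (K = 44.0 M⁻¹, k = 0.0390 M⁻¹ min⁻¹)
    starting material + protic impurity → quenched substrate (k = 0.00270 M⁻¹ min⁻¹)
    starting material + coupling partner ⇌ isomer of the product (K = 110 M⁻¹, k = 0.00360 M⁻¹ min⁻¹)
    target + catalyst ⇌ isomer of the product + catalyst, rate k4*[catalyst]*[target] forward; the back reaction follows from the equilibrium constant (k = 0.0990 M⁻¹ min⁻¹)

Scaled to cedar, the lifetime is 1.49 d; from cedar's 31.5% at 1.25 d it gives 13.6% at 2.50 d, and cedar held 23.0%.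

All runs are calculated from invented constants, noise included.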